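Carotenoid locants are used: primes on the acetoxy half, C19 = butenolide carbonyl, chain C7'≡C8'–C9'(Me)=C10'–C11'=C14'–C15'=C15–C14=C13(Me)–C12=C11(butenolide C5)–C10=C9(–C19)–C8=C7–C6.
Key disconnection: C14'–C15', the central CH–CH bond of the all-E tetraene C9'=C10'–C11'=C14'–C15'=C15–C14=C13, is made last by a Mizoroki–Heck union of a C14' dienyl iodide (left half) with the free C15'H2= terminus of a trienyl butenolide (right half), both unprotected.
Enabling feature: C15' belongs to the only monosubstituted alkene and is the ω-carbon of the acceptor chain C19(=O)–C9=C10–C11=C12–C13=C14–C15=C15' that starts in the butenolide ring; the segments C7'–C11' and C11–C15 are two copies of one C6 enynal, so each terminus needs only a one-carbon olefination (CHI for C14', CH2 for C15').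
Right half: C8–C9 by Stille coupling of an epoxycyclohexyl vinylstannane with a 3-bromobutenolide, itself made by tandem Sonogashira coupling/5-exo-dig lactonisation of (E)-2,3-dibromopropenoic acid with the C7 trienyne; left half: Takai iodo-olefination of the enal from Sonogashira coupling of the ring enol triflate with the same enynal.
Ring order: both carbocycles come intact from (4R,6R)-actinol through one common enol triflate, then the oxirane (Sharpless epoxidation, step 10), then the butenolide (step 17); no ring is formed in the key step.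

Key step: step 19

Assumption: (4R,6R)-actinol and (2E)-3-methylpent-2-en-4-yn-1-ol are purchasable; all polyenes are handled under argon with exclusion of light.

Step 1
Reactants: 1 (4R,6R)-4-hydroxy-2,2,6-trimethylcyclohexan-1-one (actinol)
Product: 2 (4R,6R)-4-{[tert-butyl(dimethyl)silyl]oxy}-2,2,6-trimethylcyclohexan-1-one
Conditions: TBSCl, imidazole, DMF, 25 °C
Reagents that add atoms: tert-butyl(chloro)dimethylsilane, CC(C)(C)[Si](C)(C)Cl
Why: Silyl ether formation on the unhindered secondary alcohol masks the only acidic OH before enolate chemistry and touches no stereocentre.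

Step 2
Reactants: 2 (4R,6R)-4-{[tert-butyl(dimethyl)silyl]oxy}-2,2,6-trimethylcyclohexan-1-one
Product: 4 (4R)-4-{[tert-butyl(dimethyl)silyl]oxy}-2,6,6-trimethylcyclohex-1-en-1-yl trifluoromethanesulfonate, via lithium enolate 3 (not isolated)
Conditions: LiN(iPr)2, THF, −78 → 0 °C; then PhNTf2, −78 → 25 °C
Reagents that add atoms: N-phenylbis(trifluoromethanesulfonimide), FC(F)(F)S(=O)(=O)N(c1ccccc1)S(=O)(=O)C(F)(F)F
Why: Enol triflate formation: the ketone has a single α-hydrogen (the other α-carbon is quaternary), so one enolate forms and its O-sulfonylation should give the tetrasubstituted enol triflate, erasing the methyl-bearing stereocentre on purpose and leaving the carbinol centre untouched.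

Step 3
Reactants: 4 (4R)-4-{[tert-butyl(dimethyl)silyl]oxy}-2,6,6-trimethylcyclohex-1-en-1-yl trifluoromethanesulfonate
Product: 5 (4R)-4-hydroxy-2,6,6-trimethylcyclohex-1-en-1-yl trifluoromethanesulfonate
Conditions: HF (48 % aq.), MeCN, 0 → 25 °C
Reagents that add atoms: none
Why: Acidic fluoride desilylation, chosen because an enol triflate is inert to aqueous HF whereas basic fluoride could attack the sulfonate.

Step 4
Reactants: 5 (4R)-4-hydroxy-2,6,6-trimethylcyclohex-1-en-1-yl trifluoromethanesulfonate
Product: 6 (1R)-3,5,5-trimethyl-4-{[(trifluoromethyl)sulfonyl]oxy}cyclohex-3-en-1-yl acetate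
Conditions: Ac2O, pyridine, DMAP (cat.), CH2Cl2, 25 °C
Reagents that add atoms: acetic anhydride, CC(=O)OC(C)=O
Why: DMAP-catalysed acylation installs the C3' acetate of the target at a robust stage without displacing the triflate.

Step 5
Reactants: 7 (2E)-3-methylpent-2-en-4-yn-1-ol
Product: 8 (2E)-3-methylpent-2-en-4-ynal
Conditions: MnO2 (activated, excess), CH2Cl2, 25 °C
Reagents that add atoms: none
Why: Chemoselective MnO2 oxidation of the primary allylic alcohol should stop at the enal and leave the E alkene and the terminal alkyne untouched, the volatile product being carried on as a concentrated solution.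

Step 6
Reactants: 6 (1R)-3,5,5-trimethyl-4-{[(trifluoromethyl)sulfonyl]oxy}cyclohex-3-en-1-yl acetate; 8 (2E)-3-methylpent-2-en-4-ynal
Product: 9 (1R)-3,5,5-trimethyl-4-[(3E)-3-methyl-5-oxopent-3-en-1-yn-1-yl]cyclohex-3-en-1-yl acetate
Conditions: Pd(PPh3)4 (5 mol %), CuI (10 mol %), Et3N, DMF, 25 → 45 °C
Reagents that add atoms: none
Why: Sonogashira coupling of the enol triflate with the terminal alkyne forms the C6'–C7' bond and thus the 7',8'-alkyne, a tertiary amine being used so that the enal is not attacked and the acetate and alkene geometry are preserved.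

Step 7
Reactants: 9 (1R)-3,5,5-trimethyl-4-[(3E)-3-methyl-5-oxopent-3-en-1-yn-1-yl]cyclohex-3-en-1-yl acetate
Product: 10 (1R)-4-[(3E,5E)-6-iodo-3-methylhexa-3,5-dien-1-yn-1-yl]-3,5,5-trimethylcyclohex-3-en-1-yl acetate
Conditions: CrCl2 (6 equiv), CHI3 (2 equiv), THF, 0 → 25 °C, dark
Reagents that add atoms: iodoform, IC(I)I
Why: Takai iodo-olefination: the gem-dimetallic carbenoid formed from CHI3 and CrCl2 adds to the aldehyde and anti-elimination should give the E C11'=C14' iodoalkene, adding C14' as the coupling terminus while acetate and enyne are tolerated.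

Step 8
Reactants: 4 (4R)-4-{[tert-butyl(dimethyl)silyl]oxy}-2,6,6-trimethylcyclohex-1-en-1-yl trifluoromethanesulfonate
Product: 11 methyl (4R)-4-{[tert-butyl(dimethyl)silyl]oxy}-2,6,6-trimethylcyclohex-1-ene-1-carboxylate
Conditions: Pd(OAc)2 (5 mol %), PPh3 (10 mol %), CO (1 atm), MeOH, Et3N, DMF, 60 °C
Reagents that add atoms: carbon monoxide, [C-]#[O+]; methanol, CO
Why: Palladium-catalysed methoxycarbonylation of the enol triflate (oxidative addition, CO insertion, methanolysis of the acyl–Pd bond) introduces C7 as an ester without touching the silyl ether.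

Step 9
Reactants: 11 methyl (4R)-4-{[tert-butyl(dimethyl)silyl]oxy}-2,6,6-trimethylcyclohex-1-ene-1-carboxylate
Product: 12 [(4R)-4-{[tert-butyl(dimethyl)silyl]oxy}-2,6,6-trimethylcyclohex-1-en-1-yl]methanol
Conditions: iBu2AlH (2.5 equiv), CH2Cl2, −78 → 0 °C; aq. KNaC4H4O6 work-up
Reagents that add atoms: none
Why: 1,2-Reduction of the conjugated ester by the aluminium hydride gives the primary allylic alcohol needed as the directing handle for the epoxidation.

Step 10
Reactants: 12 [(4R)-4-{[tert-butyl(dimethyl)silyl]oxy}-2,6,6-trimethylcyclohex-1-en-1-yl]methanol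
Product: 13 [(1R,4S,6R)-4-{[tert-butyl(dimethyl)silyl]oxy}-2,2,6-trimethyl-7-oxabicyclo[4.1.0]heptan-1-yl]methanol
Conditions: Ti(OiPr)4 (20 mol %), D-(−)-diethyl tartrate (24 mol %), t-BuOOH, 4 Å molecular sieves, CH2Cl2, −20 °C
Reagents that add atoms: tert-butyl hydroperoxide, CC(C)(C)OO
Why: Sharpless asymmetric epoxidation of the allylic alcohol, in which the catalyst formed from Ti(OiPr)4 and D-(−)-diethyl tartrate should deliver oxygen by reagent control to the alkene face anti to the silyloxy group and so set both oxirane centres (C1 R, C6 R; 5R,6S of the target in carotenoid numbering).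

Step 11
Reactants: 13 [(1R,4S,6R)-4-{[tert-butyl(dimethyl)silyl]oxy}-2,2,6-trimethyl-7-oxabicyclo[4.1.0]heptan-1-yl]methanol
Product: 14 (1S,4S,6R)-4-{[tert-butyl(dimethyl)silyl]oxy}-2,2,6-trimethyl-7-oxabicyclo[4.1.0]heptane-1-carbaldehyde
Conditions: Pr4N[RuO4] (5 mol %), N-methylmorpholine N-oxide, 4 Å molecular sieves, CH2Cl2, 25 °C
Reagents that add atoms: none
Why: Ley–Griffith oxidation converts the neopentyl-type epoxy alcohol into the non-enolisable aldehyde under neutral conditions that spare oxirane and silyl ether (the C1 descriptor changes only through CIP priorities).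

Step 12
Reactants: 14 (1S,4S,6R)-4-{[tert-butyl(dimethyl)silyl]oxy}-2,2,6-trimethyl-7-oxabicyclo[4.1.0]heptane-1-carbaldehyde
Product: 15 (1S,4S,6R)-4-hydroxy-2,2,6-trimethyl-7-oxabicyclo[4.1.0]heptane-1-carbaldehyde
Conditions: Bu4NF, THF, 0 → 25 °C
Reagents that add atoms: none
Why: Fluoride desilylation at this small, non-enolisable stage frees the C3 hydroxyl of the target so that no protecting group has to be removed from a polyene later.

Step 13
Reactants: 16 dibromomethane
Product: 18 tributyl(dibromomethyl)stannane, via dibromomethyllithium 17 (not isolated)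
Conditions: LiN(iPr)2, THF/Et2O, −95 °C; then Bu3SnCl, −95 → −78 °C
Reagents that add atoms: tributyltin chloride, CCCC[Sn](Cl)(CCCC)CCCC
Why: Deprotonation of CH2Br2 gives a lithium carbenoid that is persistent at this temperature and should be stannylated faster than it decomposes, giving the reagent for the Takai-type stannyl-olefination.

Step 14
Reactants: 15 (1S,4S,6R)-4-hydroxy-2,2,6-trimethyl-7-oxabicyclo[4.1.0]heptane-1-carbaldehyde; 18 tributyl(dibromomethyl)stannane
Product: 20 (1R,3S,6S)-1,5,5-trimethyl-6-[(E)-2-(tributylstannyl)ethenyl]-7-oxabicyclo[4.1.0]heptan-3-ol, via tributyl(diiodomethyl)stannane 19 (not isolated)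
Conditions: CrCl2 (8 equiv), LiI (4 equiv), DMF/THF, 25 °C, dark
Reagents that add atoms: none
Why: Takai-type stannyl-olefination: halide exchange with LiI gives the diiodide, whose gem-dimetallic derivative formed with CrCl2 adds to the aldehyde and eliminates anti to give the E C7=C8 vinylstannane directly, with no palladium hydride or strong nucleophile that could open the oxirane and with tolerance of the free hydroxyl.

Step 15
Reactants: 8 (2E)-3-methylpent-2-en-4-ynal
Product: 21 (3E)-3-methylhexa-3,5-dien-1-yne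
Conditions: Ph3PCH3Br, KN(SiMe3)2, Et2O, 0 °C; then 8, −78 → 25 °C
Reagents that add atoms: methyltriphenylphosphonium bromide, C[P+](c1ccccc1)(c1ccccc1)c1ccccc1.[Br-]
Why: Wittig methylenation adds C15' as the free =CH2 terminus; the ylide is too weakly basic to deprotonate the alkyne, the E C13=C14 bond is untouched, and the volatile hydrocarbon is used as a solution.

Step 16
Reactants: 22 propiolic acid
Product: 23 (2E)-2,3-dibromoprop-2-enoic acid
Conditions: Br2 (1.0 equiv), CHCl3, 0 → 25 °C, dark
Reagents that add atoms: bromine, BrBr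
Why: Ionic anti-addition of bromine to the alkyne places the C3 bromine cis to the carboxyl group, the geometry needed for lactonisation after coupling.

Step 17
Reactants: 23 (2E)-2,3-dibromoprop-2-enoic acid; 21 (3E)-3-methylhexa-3,5-dien-1-yne
Product: 25 (5Z)-3-bromo-5-[(2E)-2-methylpenta-2,4-dien-1-ylidene]furan-2(5H)-one, via bromoenynoic acid 24 (not isolated)
Conditions: PdCl2(PPh3)2 (5 mol %), CuI (10 mol %), Et3N, MeCN, 25 °C, dark
Reagents that add atoms: none
Why: Tandem Sonogashira coupling/5-exo-dig lactonisation: the β-bromine (cis to CO2H) undergoes oxidative addition faster than the α-bromine, and the resulting enynoic acid should cyclise by anti-oxymetalation and protodemetalation, closing the butenolide ring and fixing the Z C11=C12 ylidene bond while the α-bromine (future C9) survives.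

Step 18
Reactants: 25 (5Z)-3-bromo-5-[(2E)-2-methylpenta-2,4-dien-1-ylidene]furan-2(5H)-one; 20 (1R,3S,6S)-1,5,5-trimethyl-6-[(E)-2-(tributylstannyl)ethenyl]-7-oxabicyclo[4.1.0]heptan-3-ol
Product: 26 (5Z)-3-{(E)-2-[(1S,4S,6R)-4-hydroxy-2,2,6-trimethyl-7-oxabicyclo[4.1.0]heptan-1-yl]ethenyl}-5-[(2E)-2-methylpenta-2,4-dien-1-ylidene]furan-2(5H)-one
Conditions: Pd2(dba)3 (2.5 mol %), AsPh3 (20 mol %), DMF, 25 → 40 °C, dark
Reagents that add atoms: none
Why: Stille coupling of the α-bromo enoate carbon with the E-vinylstannane forms C8–C9 with retention at both alkenes under neutral conditions, transmetalation outpacing Heck insertion into the terminal alkene, while the fully substituted vinyl oxirane is too hindered to ionise to a π-allyl complex and the free hydroxyl needs no protection.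

Step 19
Reactants: 26 (5Z)-3-{(E)-2-[(1S,4S,6R)-4-hydroxy-2,2,6-trimethyl-7-oxabicyclo[4.1.0]heptan-1-yl]ethenyl}-5-[(2E)-2-methylpenta-2,4-dien-1-ylidene]furan-2(5H)-one; 10 (1R)-4-[(3E,5E)-6-iodo-3-methylhexa-3,5-dien-1-yn-1-yl]-3,5,5-trimethylcyclohex-3-en-1-yl acetate
Product: 27 pyrrhoxanthin (target)
Conditions: Pd(OAc)2 (10 mol %), P(2-furyl)3 (20 mol %), Ag2CO3 (1.0 equiv), 10 (1.2 equiv), DMF, 25 → 40 °C, dark, Ar
Reagents that add atoms: none
Why: Mizoroki–Heck alkenylation, whose closest precedent is the silver-promoted Heck vinylation of terminal 1,3-dienes and 2,4-dienoates with alkenyl iodides to all-E polyenes: zerovalent palladium inserts into the C14'–I bond of 10 with retention of the C11'=C14' geometry, the alkenyl–Pd bond adds syn across C15=C15' of 26 with carbon going to the unsubstituted C15', and syn β-hydride elimination from the C15-bound, π-allyl-stabilised palladium towards C15' restores conjugation and gives the E C15=C15' bond because the two chain ends sit anti in the eliminating rotamer. No ring is closed and no stereocentre is created; the only new stereo-element is the C15=C15' double bond, fixed as described, and all existing centres and alkene geometries are spectators. The step needs site-selectivity for one alkene and regioselectivity for its CH2 carbon, and the substrate secures both, since C15=C15' is the only monosubstituted alkene present (all others are di- to tetrasubstituted) and C15' is the sterically open ω-carbon of the acceptor chain C19(=O)–C9=C10–C11=C12–C13=C14–C15=C15'. Ag2CO3 removes iodide (cationic pathway, insertion near room temperature), quenches HI without a nucleophilic base and suppresses palladium hydride re-addition, so acetate, enol lactone, free C3 hydroxyl and vinyl oxirane should stay intact. In this one operation the two unprotected halves should give the complete C37 skeleton with all six stereogenic double bonds and four stereocentres in place, and neither terminus needs a tin or boron group.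

Compound list
1 | (4R,6R)-4-hydroxy-2,2,6-trimethylcyclohexan-1-one (actinol) | O[C@@H]1C[C@@H](C)C(=O)C(C)(C)C1 | starting material
2 | (4R,6R)-4-{[tert-butyl(dimethyl)silyl]oxy}-2,2,6-trimethylcyclohexan-1-one | CC(C)(C)[Si](C)(C)O[C@@H]1C[C@@H](C)C(=O)C(C)(C)C1 | intermediate
3 | lithium (4R)-4-{[tert-butyl(dimethyl)silyl]oxy}-2,6,6-trimethylcyclohex-1-en-1-olate (not isolated) | CC(C)(C)[Si](C)(C)O[C@@H]1CC(C)=C(O[Li])C(C)(C)C1 | intermediate
4 | (4R)-4-{[tert-butyl(dimethyl)silyl]oxy}-2,6,6-trimethylcyclohex-1-en-1-yl trifluoromethanesulfonate | CC(C)(C)[Si](C)(C)O[C@@H]1CC(C)=C(OS(=O)(=O)C(F)(F)F)C(C)(C)C1 | intermediate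
5 | (4R)-4-hydroxy-2,6,6-trimethylcyclohex-1-en-1-yl trifluoromethanesulfonate | O[C@@H]1CC(C)=C(OS(=O)(=O)C(F)(F)F)C(C)(C)C1 | intermediate
6 | (1R)-3,5,5-trimethyl-4-{[(trifluoromethyl)sulfonyl]oxy}cyclohex-3-en-1-yl acetate | CC(=O)O[C@@H]1CC(C)=C(OS(=O)(=O)C(F)(F)F)C(C)(C)C1 | intermediate
7 | (2E)-3-methylpent-2-en-4-yn-1-ol | C#C/C(C)=C/CO | starting material
8 | (2E)-3-methylpent-2-en-4-ynal | C#C/C(C)=C/C=O | intermediate
9 | (1R)-3,5,5-trimethyl-4-[(3E)-3-methyl-5-oxopent-3-en-1-yn-1-yl]cyclohex-3-en-1-yl acetate | CC(=O)O[C@@H]1CC(C)=C(C#C/C(C)=C/C=O)C(C)(C)C1 | intermediate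
10 | (1R)-4-[(3E,5E)-6-iodo-3-methylhexa-3,5-dien-1-yn-1-yl]-3,5,5-trimethylcyclohex-3-en-1-yl acetate | CC(=O)O[C@@H]1CC(C)=C(C#C/C(C)=C/C=C/I)C(C)(C)C1 | intermediate
11 | methyl (4R)-4-{[tert-butyl(dimethyl)silyl]oxy}-2,6,6-trimethylcyclohex-1-ene-1-carboxylate | CC(C)(C)[Si](C)(C)O[C@@H]1CC(C)=C(C(=O)OC)C(C)(C)C1 | intermediate
12 | [(4R)-4-{[tert-butyl(dimethyl)silyl]oxy}-2,6,6-trimethylcyclohex-1-en-1-yl]methanol | CC(C)(C)[Si](C)(C)O[C@@H]1CC(C)=C(CO)C(C)(C)C1 | intermediate
13 | [(1R,4S,6R)-4-{[tert-butyl(dimethyl)silyl]oxy}-2,2,6-trimethyl-7-oxabicyclo[4.1.0]heptan-1-yl]methanol (oxirane anti to the silyloxy group) | OC[C@@]12O[C@]1(C)C[C@@H](O[Si](C)(C)C(C)(C)C)CC2(C)C | intermediate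
14 | (1S,4S,6R)-4-{[tert-butyl(dimethyl)silyl]oxy}-2,2,6-trimethyl-7-oxabicyclo[4.1.0]heptane-1-carbaldehyde | O=C[C@@]12O[C@]1(C)C[C@@H](O[Si](C)(C)C(C)(C)C)CC2(C)C | intermediate
15 | (1S,4S,6R)-4-hydroxy-2,2,6-trimethyl-7-oxabicyclo[4.1.0]heptane-1-carbaldehyde | O=C[C@@]12O[C@]1(C)C[C@@H](O)CC2(C)C | intermediate
16 | dibromomethane | BrCBr | starting material
17 | dibromomethyllithium (not isolated) | [Li]C(Br)Br | intermediate
18 | tributyl(dibromomethyl)stannane | CCCC[Sn](CCCC)(CCCC)C(Br)Br | intermediate
19 | tributyl(diiodomethyl)stannane (not isolated) | CCCC[Sn](CCCC)(CCCC)C(I)I | intermediate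
20 | (1R,3S,6S)-1,5,5-trimethyl-6-[(E)-2-(tributylstannyl)ethenyl]-7-oxabicyclo[4.1.0]heptan-3-ol | CCCC[Sn](CCCC)(CCCC)/C=C/[C@@]12O[C@]1(C)C[C@@H](O)CC2(C)C | intermediate
21 | (3E)-3-methylhexa-3,5-dien-1-yne | C#C/C(C)=C/C=C | intermediate
22 | propiolic acid | C#CC(=O)O | starting material
23 | (2E)-2,3-dibromoprop-2-enoic acid (C3 bromine cis to CO2H) | OC(=O)/C(Br)=C\Br | intermediate
24 | (2E,6E)-2-bromo-6-methylnona-2,6,8-trien-4-ynoic acid (not isolated; alkynyl group cis to CO2H) | OC(=O)/C(Br)=C\C#C/C(C)=C/C=C | intermediate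
25 | (5Z)-3-bromo-5-[(2E)-2-methylpenta-2,4-dien-1-ylidene]furan-2(5H)-one | C=C/C=C(C)/C=C1C=C(Br)C(=O)O/1 | intermediate
26 | (5Z)-3-{(E)-2-[(1S,4S,6R)-4-hydroxy-2,2,6-trimethyl-7-oxabicyclo[4.1.0]heptan-1-yl]ethenyl}-5-[(2E)-2-methylpenta-2,4-dien-1-ylidene]furan-2(5H)-one | C=C/C=C(C)/C=C1C=C(/C=C/[C@@]23O[C@]2(C)C[C@@H](O)CC3(C)C)C(=O)O/1 | intermediate
27 | pyrrhoxanthin: (3'R)-acetoxy-7',8'-alkynyl cyclohexene half joined through the all-E polyene and the Z-ylidene butenolide to the (3S,5R,6S)-5,6-epoxy-3-hydroxy half | CC(=O)O[C@@H]1CC(C)=C(C#C/C(C)=C/C=C/C=C/C=C(C)/C=C2C=C(/C=C/[C@@]34O[C@]3(C)C[C@@H](O)CC4(C)C)C(=O)O/2)C(C)(C)C1 | target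

Total step count: 19. Longest linear sequence: 10 steps (steps 1, 2, 8, 9, 10, 11, 12, 14, 18, 19).

Steps most likely to fail

1. Step 19 (Heck union). What may go wrong: slow β-hydride elimination from the π-allyl palladium intermediate with loss of regio- and E-control (deconjugated or Z trienes), insertion of a second alkenyl group, and light- or palladium-hydride-induced isomerisation of the heptaene. Fallback (the same bond by Suzuki–Miyaura coupling): it sets out from enynal 8, which is converted by Takai–Utimoto boryl-olefination (Cl2CHB(pin), CrCl2, LiI, THF, 25 °C) into the dienyl pinacol boronate F1. F1 and acid 23 give, under the conditions of step 17, the boryl bromobutenolide F2. Base-free Stille coupling of F2 with stannane 20 under the conditions of step 18, in which a pinacol boronate is inert, gives the right-half boronate F3. F3 and iodide 10 are then joined by Suzuki–Miyaura coupling (Pd(PPh3)4, aq. K3PO4, THF, 25 °C, dark), which comes back to the route at 27.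

2. Step 17 (tandem coupling/lactonisation). What may go wrong: 6-endo-dig closure to the isomeric 2-pyranone, a second alkynylation at the α-bromine, and evaporative loss or oligomerisation of trienyne 21. Fallback (coupling and ring closure separated): it sets out from acid 23, which is esterified (MeOH, H2SO4 cat., 60 °C) to methyl (2E)-2,3-dibromoprop-2-enoate F4. C3-selective Sonogashira coupling of F4 with 21 (Pd(PPh3)4, CuI, Et3N, MeCN, 25 °C) gives the methyl bromoenynoate F5, which cannot lactonise. Saponification (LiOH, THF/H2O, 0 °C) gives acid 24, this time isolated, and AgNO3 (10 mol %, acetone, 25 °C) closes it 5-exo-dig, coming back to the route at 25.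

3. Step 14 (stannyl-olefination). What may go wrong: sluggish addition of the bulky chromium carbenoid to the neopentyl-type aldehyde, iodide opening of the oxirane during a long reaction time, and erosion of E-selectivity. Fallback (iodo-olefination, then tin by metal exchange): it sets out from the silyl-protected aldehyde 14. Takai iodo-olefination (CrCl2, CHI3, THF, 0 → 25 °C) gives the silyl-protected (E)-iodoalkene F6. Iodine–lithium exchange (t-BuLi, 2 equiv, Et2O, −78 °C) and quench with Bu3SnCl give the silyl-protected vinylstannane F7. Bu4NF (THF, 0 °C) removes the silyl group and comes back to the route at 20.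

Further compounds
F1 | step 19 | 4,4,5,5-tetramethyl-2-[(1E,3E)-4-methylhexa-1,3-dien-5-yn-1-yl]-1,3,2-dioxaborolane | C#C/C(C)=C/C=C/B1OC(C)(C)C(C)(C)O1
F2 | step 19 | (5Z)-3-bromo-5-[(2E,4E)-2-methyl-5-(4,4,5,5-tetramethyl-1,3,2-dioxaborolan-2-yl)penta-2,4-dien-1-ylidene]furan-2(5H)-one | CC1(C)OB(/C=C/C=C(C)/C=C2C=C(Br)C(=O)O/2)OC1(C)C
F3 | step 19 | (5Z)-3-{(E)-2-[(1S,4S,6R)-4-hydroxy-2,2,6-trimethyl-7-oxabicyclo[4.1.0]heptan-1-yl]ethenyl}-5-[(2E,4E)-2-methyl-5-(4,4,5,5-tetramethyl-1,3,2-dioxaborolan-2-yl)penta-2,4-dien-1-ylidene]furan-2(5H)-one | CC1(C)OB(/C=C/C=C(C)/C=C2C=C(/C=C/[C@@]34O[C@]3(C)C[C@@H](O)CC4(C)C)C(=O)O/2)OC1(C)C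
F4 | step 17 | methyl (2E)-2,3-dibromoprop-2-enoate | COC(=O)/C(Br)=C\Br
F5 | step 17 | methyl (2E,6E)-2-bromo-6-methylnona-2,6,8-trien-4-ynoate | COC(=O)/C(Br)=C\C#C/C(C)=C/C=C
F6 | step 14 | tert-butyl({(1R,3S,6S)-6-[(E)-2-iodoethenyl]-1,5,5-trimethyl-7-oxabicyclo[4.1.0]heptan-3-yl}oxy)dimethylsilane | I/C=C/[C@@]12O[C@]1(C)C[C@@H](O[Si](C)(C)C(C)(C)C)CC2(C)C
F7 | step 14 | tert-butyl(dimethyl)({(1R,3S,6S)-1,5,5-trimethyl-6-[(E)-2-(tributylstannyl)ethenyl]-7-oxabicyclo[4.1.0]heptan-3-yl}oxy)silane | CCCC[Sn](CCCC)(CCCC)/C=C/[C@@]12O[C@]1(C)C[C@@H](O[Si](C)(C)C(C)(C)C)CC2(C)C
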